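A millimolar of J is the unit I count in. Q is Z with two ligands exchanged, so one Z that reaches Q has paid two J, one at each fork, and a Q once made can still be lost.

| flask | Z | J | remark | time |
|---|---|---|---|---|
| amber | 1.5 mM | 21 mM | run made earlier |  |
| teal | 1.5 mM | 7.1 mM | run made earlier |  |
| spring | 1.5 mM | 14.2 mM |  | 6.0 min |
| winter | 5.0 mM | 14.2 mM |  | 6.0 min |
| summer | 15 mM | 14.2 mM |  | 6.0 min |

| run | time / min | Q / % |
|---|---|---|
| amber | 0.417 | 7.9 |
| amber | 1.33 | 27.7 |
| amber | 2.50 | 30.4 |
| amber | 4.00 | 21.3 |
| teal | 0.833 | 3.3 |
| teal | 2.00 | 9.2 |
| teal | 2.50 | 10.9 |
| teal | 4.00 | 12.8 |

(scatter of a reading: 0.3 percentage points)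

1. [Q] at the end for spring, winter, summer, in this order
2. the shape of the row from first to last (falls, then rises / rises all the way / rises, then falls / hardly changes / falls all the way)

- "hardly changes" means that all values lie within two and a half points (for a concentration: within two and a half percent of the largest)

The settings I can turn are J's charge, the time and Z's charge. By hand, J's charge should act at both forks: if each exchange is first order in J, early Q goes as the square of J and the square of time. In the readings, Q over time squared at the first point stands 9.55 times higher in amber than in teal, and the square of their J ratio is 8.75, so I take both forks to be paid in J.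

By hand, time should first raise Q and then lower it. Amber reads 30.4% at 2.50 min and 21.3% at 4.00 min, so Q is a passing amount there, and the asked time lies later than amber's last reading.

Z's charge is the setting this row turns. By hand, with J to spare, Q in millimolar should grow with Z, but every Z draws on the same J. Spring has 4.73, winter 1.42 and summer 0.473 of what I call the J budget, the charge of J over two times the charge of Z. Above one, J can pay both forks for each Z. Below one, the charge of J falls short of paying both forks for each Z, so J is the limiting reagent for the double exchange, and I reckon that an extra Z then draws on the J that a once-exchanged Z needs at its second fork. So I reckon a rise from spring to winter, whose budget is more than one, and a fall to summer, whose budget is less than one. I put the turn where the budget is one, at 7.10 mM of Z.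

The forecast gives 0.19 mM, 0.46 mM and 0.3 mM, with the shape rises, then falls, and says of summer “feed stalls while Q keeps decaying”. My budget gives the same shape and no values.

The flasks give 0.200 mM, 0.486 mM and 0.433 mM, with the shape rises, then falls, so summer stands 0.133 mM above the forecast.

    Z + J ⇌ D + G (K = 5.50, k = 1.65 M⁻¹ s⁻¹)
    G + J ⇌ D + Q (K = 0.640, k = 0.567 M⁻¹ s⁻¹)
    Q → E (k = 0.00912 s⁻¹)
    Q ⇌ L (K = 1.94, k = 0.00204 s⁻¹)

In summer at 6.00 min, J stands at 15.8% of its charge, while 38.7% of the charged Z is still Z and 43.0% is G. Winter's budget of 1.42 and summer's of 0.473 lie on either side of one. The row turns at 7.5 mM of Z, where the budget reads 0.944.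

(The numbers in the tables are calculated from invented constants.)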